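**Plan** (germacrane numbering: ring C1–C10; lactone C6–O–C12(=O)–C11(=C13H2)–C7; C14 on C10, C15 on C4)
1. Retrosynthesis first removes the C1–C10 epoxide oxygen and the C8 epoxyangelate. It then cuts C6–C7, C11–C12 and O–C12 in one [2+2+1] event, giving an acyclic (Z)-enal/terminal allene plus CO.
2. Enabling feature: the five-membered ring O–C12–C11–C7–C6 with its exocyclic C11=C13H2 is the retron of aldehyde (C6=O) + proximal allene π-bond (C7=C11) + CO. C6–C7 is also a bond of the ten-membered carbocycle, so one coupling closes both rings.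
3. The chain is cut at C3–C4 (Nozaki–Hiyama–Kishi), C1–C2 and C10–C14 (carboalumination/oxirane), C8–C9 (propargylation) and C11–C13 (allene homologation).
4. Forward order: C7/C11/C8 + C9/C10/C1, then C14 and C2–C3, then C13, then C4–C6/C15, then C3 ester and C6 aldehyde, then both rings at once, then the C8 ester, then the epoxide.
5. Stereochemistry: C8 comes from catalyst control, C3 from ligand control, Z-C4=C5 from trans-hydroalumination/iodination and E-C1=C10 from syn-carboalumination. C7 and C6 are relayed from C8 in the key step, C1/C10 come from peripheral attack on the macrocycle, and C2′/C3′ from Sharpless epoxidation.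
6. Helpers: a bulky O8–TBS ether (face director, removed after ring closure) and C1=C10 kept at the alkene level until the last step.

Key step: step 13

Assumption: the sense of induction in the two catalyst-controlled additions (steps 1 and 9) is taken from the usual facial models; if either is opposite, the antipodal catalyst or ligand is used.

Step 1
Reactants: 1 3-(trimethylsilyl)prop-2-ynal; 2 allenylboronic acid pinacol ester
Product: 4 (3R)-1-(trimethylsilyl)hexa-1,5-diyn-3-ol, via O-boryl ether 3 (not isolated)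
Conditions: (R)-TRIP phosphoric acid (10 mol %), 4 Å MS, toluene, −20 °C; aqueous work-up
Reagents that add atoms: none
Why: Chiral-phosphoric-acid-catalysed asymmetric propargylation (allenylboration through a closed six-membered SE2′ transition state) should deliver the propargyl group to the Re face of the ynal and so set C8 as R, the TMS cap keeping the two alkynes distinguishable later.

Step 2
Reactants: 4 (3R)-1-(trimethylsilyl)hexa-1,5-diyn-3-ol
Product: 5 (3R)-3-(tert-butyldimethylsilyloxy)-1-(trimethylsilyl)hexa-1,5-diyne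
Conditions: TBSCl, imidazole, DMF, rt
Reagents that add atoms: tert-butyldimethylsilyl chloride, CC(C)(C)[Si](C)(C)Cl
Why: Standard imidazole-promoted silylation turns the C8 carbinol into a bulky, non-coordinating TBS ether that tolerates the organoaluminium, Cr(II) and Mo(0) steps and later steers the key step, without touching the stereocentre.

Step 3
Reactants: 5 (3R)-3-(tert-butyldimethylsilyloxy)-1-(trimethylsilyl)hexa-1,5-diyne
Product: 7 (3E,6R)-6-(tert-butyldimethylsilyloxy)-4-methyl-8-(trimethylsilyl)oct-3-en-7-yn-1-ol, via (E)-alkenyldimethylalane 6 (not isolated)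
Conditions: AlMe3, Cp2ZrCl2 (cat.), CH2Cl2, 0 °C→rt; n-BuLi, hexane/THF, −78→0 °C; oxirane, 0 °C→rt; aqueous quench
Reagents that add atoms: trimethylaluminium, C[Al](C)C; oxirane, C1CO1
Why: Negishi Zr-catalysed carboalumination adds Me and Al syn across the terminal alkyne only (the silylalkyne is inert), which fixes the E geometry of C1=C10 and places C14 on C10, and after ate-complex formation with n-BuLi the alkenyl–Al bond opens oxirane with retention to add C2–C3.

Step 4
Reactants: 7 (3E,6R)-6-(tert-butyldimethylsilyloxy)-4-methyl-8-(trimethylsilyl)oct-3-en-7-yn-1-ol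
Product: 8 (3E,6R)-6-(tert-butyldimethylsilyloxy)-4-methyloct-3-en-7-yn-1-ol
Conditions: K2CO3 (0.2 equiv), MeOH, rt
Reagents that add atoms: none
Why: Base-catalysed protodesilylation of an alkynylsilane in methanol is selective for the C(sp)–Si bond and leaves the TBS ether, the alkene and C8 untouched.

Step 5
Reactants: 8 (3E,6R)-6-(tert-butyldimethylsilyloxy)-4-methyloct-3-en-7-yn-1-ol
Product: 10 (3E,6R)-6-(tert-butyldimethylsilyloxy)-4-methylnona-3,7,8-trien-1-ol, via N,N-dicyclohexylpropargylamine 9 (not isolated)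
Conditions: (CH2O)n, Cy2NH, CuI (0.5 equiv), dioxane, reflux
Reagents that add atoms: paraformaldehyde (as formaldehyde), C=O
Why: Crabbé–Ma allene homologation, in which Cu-catalysed Mannich coupling gives propargylamine 9 and a Cu-assisted 1,5-hydride shift with loss of the imine turns C7≡C11 into the terminal allene C7=C11=C13 without involving the C8–O bond.

Step 6
Reactants: 11 but-2-yn-1-ol
Product: 13 (2Z)-3-iodobut-2-en-1-ol, via sodium oxaaluminate 12 (not isolated)
Conditions: Red-Al, Et2O, 0 °C→rt; I2, THF, −78→0 °C; aqueous work-up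
Reagents that add atoms: iodine, II
Why: Hydroxyl-directed trans-hydroalumination of the propargylic alcohol puts aluminium on the methyl-bearing carbon cis to CH2OH (ring 12) and iodinolysis with retention gives the Z-iodide, the source of the Z-C4=C5 geometry.

Step 7
Reactants: 13 (2Z)-3-iodobut-2-en-1-ol
Product: 14 (2Z)-3-iodobut-2-enyl triethylsilyl ether
Conditions: TESCl, imidazole, CH2Cl2, 0 °C
Reagents that add atoms: chlorotriethylsilane, CC[Si](Cl)(CC)CC
Why: Routine silylation gives a primary TES ether that can later be removed in the presence of the secondary TBS ether.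

Step 8
Reactants: 10 (3E,6R)-6-(tert-butyldimethylsilyloxy)-4-methylnona-3,7,8-trien-1-ol
Product: 15 (3E,6R)-6-(tert-butyldimethylsilyloxy)-4-methylnona-3,7,8-trienal
Conditions: Dess–Martin periodinane, CH2Cl2, 0 °C; short silica plug, used at once
Reagents that add atoms: none
Why: Dess–Martin oxidation works at 0 °C without base, so that the β,γ-unsaturated aldehyde should form without migration of C1=C10 into conjugation and is used at once.

Step 9
Reactants: 15 (3E,6R)-6-(tert-butyldimethylsilyloxy)-4-methylnona-3,7,8-trienal; 14 (2Z)-3-iodobut-2-enyl triethylsilyl ether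
Product: 16 (2Z,4S,6E,9R)-9-(tert-butyldimethylsilyloxy)-3,7-dimethyl-1-(triethylsilyloxy)dodeca-2,6,10,11-tetraen-4-ol
Conditions: CrCl2 (4 equiv), chiral 2-(2-sulfonamidophenyl)oxazoline ligand (enantiomer for Re-face addition), Et3N, NiCl2 (2 mol %), THF, rt
Reagents that add atoms: none
Why: Asymmetric Nozaki–Hiyama–Kishi coupling, in which Ni inserts into the C–I bond with retention of the Z geometry, the alkenylchromium(III) reagent is non-basic enough to spare the enolisable β,γ-unsaturated aldehyde, and the Cr-bound chiral ligand should direct addition to the Re face and set C3 as S.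

Step 10
Reactants: 16 (2Z,4S,6E,9R)-9-(tert-butyldimethylsilyloxy)-3,7-dimethyl-1-(triethylsilyloxy)dodeca-2,6,10,11-tetraen-4-ol
Product: 17 (2Z,4S,6E,9R)-9-(tert-butyldimethylsilyloxy)-3,7-dimethyl-1-(triethylsilyloxy)dodeca-2,6,10,11-tetraen-4-yl 3-methylbutanoate
Conditions: isovaleryl chloride, pyridine, DMAP (cat.), CH2Cl2, 0 °C→rt
Reagents that add atoms: 3-methylbutanoyl chloride, CC(C)CC(=O)Cl
Why: DMAP-catalysed acylation installs the final C3 isovalerate with retention at C3 and blocks cyclisation of the later Z-γ-oxy-enal to a lactol or furan.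

Step 11
Reactants: 17 (2Z,4S,6E,9R)-9-(tert-butyldimethylsilyloxy)-3,7-dimethyl-1-(triethylsilyloxy)dodeca-2,6,10,11-tetraen-4-yl 3-methylbutanoate
Product: 18 (2Z,4S,6E,9R)-9-(tert-butyldimethylsilyloxy)-1-hydroxy-3,7-dimethyldodeca-2,6,10,11-tetraen-4-yl 3-methylbutanoate
Conditions: PPTS (cat.), MeOH/CH2Cl2, 0 °C
Reagents that add atoms: none
Why: Mild acid-catalysed methanolysis cleaves the unhindered primary TES ether far faster than the secondary TBS ether and is too weakly acidic to promote acyl migration or allylic ionisation.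

Step 12
Reactants: 18 (2Z,4S,6E,9R)-9-(tert-butyldimethylsilyloxy)-1-hydroxy-3,7-dimethyldodeca-2,6,10,11-tetraen-4-yl 3-methylbutanoate
Product: 19 (2Z,4S,6E,9R)-9-(tert-butyldimethylsilyloxy)-3,7-dimethyl-1-oxododeca-2,6,10,11-tetraen-4-yl 3-methylbutanoate
Conditions: Dess–Martin periodinane, CH2Cl2, 0 °C
Reagents that add atoms: none
Why: Dess–Martin oxidation of the Z-allylic alcohol at 0 °C should give the Z-enal without Z/E isomerisation, the allene and both isolated alkenes being inert.

Step 13
Reactants: 19 (2Z,4S,6E,9R)-9-(tert-butyldimethylsilyloxy)-3,7-dimethyl-1-oxododeca-2,6,10,11-tetraen-4-yl 3-methylbutanoate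
Product: 21 (3S,6R,7S,8R)-8-(tert-butyldimethylsilyloxy)-3-(3-methylbutanoyloxy)germacra-1(10)E,4Z,11(13)-trien-12,6-olide, via oxamolybdacyclopentane 20 (not isolated)
Conditions: Mo(CO)3(DMF)3 (2 equiv, freshly made from Mo(CO)6/DMF), THF, syringe-pump addition of 19 to 2 mM, Ar, 25→45 °C; then air, filtration through silica
Reagents that add atoms: tricarbonyltris(N,N-dimethylformamide)molybdenum(0) (donor of one CO), [Mo].[C-]#[O+].[C-]#[O+].[C-]#[O+].CN(C)C=O.CN(C)C=O.CN(C)C=O
Why: Proposed new method: loss of the labile DMF ligands lets one fac-Mo(CO)3 fragment bind the C6 aldehyde (η2) and the proximal C7=C11 π-bond of the allene at the same time, oxidative cyclisation then forms C6–C7 and oxamolybdacycle 20, migratory insertion of a CO ligand into the Mo–C11(sp2) bond forms C11–C12, and C–O reductive elimination releases the lactone with the distal allene π-bond left as the C11=C13 exo-methylene. The closest known reaction type is the Mo(0)- or Ru(0)-mediated hetero-Pauson–Khand [2+2+1] cyclocarbonylation of allenyl aldehydes (and of ynals with this same Mo complex), which has so far closed only five- and six-membered carbocycles, so the new element is the ten-membered ring. The carbocycle closes end-to-end by metal-templated coupling of the two chain termini (C6 and C7 held on one Mo, the tether pre-bent by the Z-C4=C5 and E-C1=C10 alkenes), and the five-membered lactone closes by CO insertion and reductive elimination from the five-membered metallacycle. C7 should be set by C8, the metal–aldehyde unit engaging the π-face anti to the bulky C8–OTBS bond with H-8 on the reacting face, and C6 by the preference of C5 and C8 for a trans arrangement on the metallacycle, the ring fusion that the eight-atom E,Z-diene tether spans with least transannular strain. The step needs proximal- over distal-π-bond selectivity (Mo(0) prefers the internal allene bond, and the distal mode would demand an eleven-membered ring with an endocyclic C7=C11 alkene), 1,2- over 1,4-engagement of the enal (C4 is fully substituted) and cyclisation over oligomerisation (2 mM, slow addition), while the near-ambient temperature protects the Z-enal, the allylic ester and the Cope-prone 1,5-diene.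

Step 14
Reactants: 21 (3S,6R,7S,8R)-8-(tert-butyldimethylsilyloxy)-3-(3-methylbutanoyloxy)germacra-1(10)E,4Z,11(13)-trien-12,6-olide
Product: 22 (3S,6R,7R,8R)-8-hydroxy-3-(3-methylbutanoyloxy)germacra-1(10)E,4Z,11(13)-trien-12,6-olide
Conditions: HF·pyridine, pyridine, THF, 0 °C→rt
Reagents that add atoms: none
Why: Fluoride-mediated desilylation under weakly acidic conditions removes the helper TBS group without conjugate addition to the α-methylene lactone, acyl migration or translactonisation to O8.

Step 15
Reactants: 23 methyl angelate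
Product: 24 (2Z)-2-methylbut-2-en-1-ol
Conditions: LiAlH4, Et2O, −20→0 °C
Reagents that add atoms: none
Why: Hydride reduction of the ester (1,2-reduction with LiAlH4 at low temperature) gives the allylic alcohol with the Z geometry of the angelate preserved.

Step 16
Reactants: 24 (2Z)-2-methylbut-2-en-1-ol
Product: 25 [(2R,3S)-2,3-dimethyloxiran-2-yl]methanol
Conditions: Ti(OiPr)4 (10 mol %), D-(−)-DIPT (12 mol %), TBHP (decane), 4 Å MS, CH2Cl2, −20 °C; non-aqueous work-up
Reagents that add atoms: tert-butyl hydroperoxide, CC(C)(C)OO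
Why: Sharpless asymmetric epoxidation with the D-(−)-tartrate should deliver oxygen to the alkene face that gives the (2R,3S)-epoxy alcohol, the cis relation of the C3′ methyl and CH2OH being carried over stereospecifically from the Z-alkene.

Step 17
Reactants: 25 [(2R,3S)-2,3-dimethyloxiran-2-yl]methanol
Product: 26 (2S,3S)-2,3-dimethyloxirane-2-carboxylic acid (epoxyangelic acid)
Conditions: TEMPO (cat.), PhI(OAc)2 (2.2 equiv), MeCN/H2O, rt
Reagents that add atoms: water, O
Why: TEMPO/PhI(OAc)2 oxidation in aqueous acetonitrile takes the primary alcohol through the aldehyde hydrate to the acid without opening the epoxide or touching its two stereocentres (the C2′ descriptor changes to S only by priority).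

Step 18
Reactants: 22 (3S,6R,7R,8R)-8-hydroxy-3-(3-methylbutanoyloxy)germacra-1(10)E,4Z,11(13)-trien-12,6-olide; 26 (2S,3S)-2,3-dimethyloxirane-2-carboxylic acid
Product: 28 (3S,6R,7R,8R)-8-[(2S,3S)-2,3-epoxy-2-methylbutanoyloxy]-3-(3-methylbutanoyloxy)germacra-1(10)E,4Z,11(13)-trien-12,6-olide, via mixed anhydride 27 (not isolated)
Conditions: 26, 2,4,6-trichlorobenzoyl chloride, Et3N, toluene, rt; then 22, DMAP, toluene, rt
Reagents that add atoms: none
Why: Yamaguchi esterification through mixed anhydride 27 acylates the hindered secondary C8 alcohol with retention at C8, and the quaternary glycidic acid has no epimerisable position.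

Step 19
Reactants: 28 (3S,6R,7R,8R)-8-[(2S,3S)-2,3-epoxy-2-methylbutanoyloxy]-3-(3-methylbutanoyloxy)germacra-1(10)E,4Z,11(13)-trien-12,6-olide
Product: 29 (1R,3S,6R,7R,8R,10R)-1,10-epoxy-8-[(2S,3S)-2,3-epoxy-2-methylbutanoyloxy]-3-(3-methylbutanoyloxy)germacra-4Z,11(13)-dien-12,6-olide (CNP0167461.1)
Conditions: dimethyldioxirane (1.1 equiv, acetone solution), CH2Cl2, −40→0 °C
Reagents that add atoms: dimethyldioxirane, CC1(C)OO1
Why: Electrophilic dioxirane epoxidation should pick the only electron-rich alkene, E-C1=C10 (C4=C5 is deactivated by two allylic acyloxy groups and C11=C13 is conjugated), and attack its exposed peripheral face in the heliangolide conformer, a stereospecific syn addition that gives the trans (1R,10R)-epoxide under neutral conditions that avoid transannular cyclisation.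

**Compound list**
1 | 3-(trimethylsilyl)prop-2-ynal | C[Si](C)(C)C#CC=O | starting material
2 | allenylboronic acid pinacol ester | C=C=CB1OC(C)(C)C(C)(C)O1 | starting material
3 | O-pinacolboryl ether of 4 | C#CC[C@@H](OB1OC(C)(C)C(C)(C)O1)C#C[Si](C)(C)C | intermediate
4 | (3R)-1-(trimethylsilyl)hexa-1,5-diyn-3-ol | C#CC[C@@H](O)C#C[Si](C)(C)C | intermediate
5 | (3R)-3-(tert-butyldimethylsilyloxy)-1-(trimethylsilyl)hexa-1,5-diyne | C#CC[C@@H](O[Si](C)(C)C(C)(C)C)C#C[Si](C)(C)C | intermediate
6 | (E)-alkenyldimethylalane from 5 | C[Al](C)/C=C(\C)C[C@@H](O[Si](C)(C)C(C)(C)C)C#C[Si](C)(C)C | intermediate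
7 | (3E,6R)-6-(tert-butyldimethylsilyloxy)-4-methyl-8-(trimethylsilyl)oct-3-en-7-yn-1-ol | OCC/C=C(\C)C[C@@H](O[Si](C)(C)C(C)(C)C)C#C[Si](C)(C)C | intermediate
8 | (3E,6R)-6-(tert-butyldimethylsilyloxy)-4-methyloct-3-en-7-yn-1-ol | OCC/C=C(\C)C[C@@H](O[Si](C)(C)C(C)(C)C)C#C | intermediate
9 | N,N-dicyclohexylpropargylamine (Mannich base of 8) | OCC/C=C(\C)C[C@@H](O[Si](C)(C)C(C)(C)C)C#CCN(C1CCCCC1)C1CCCCC1 | intermediate
10 | (3E,6R)-6-(tert-butyldimethylsilyloxy)-4-methylnona-3,7,8-trien-1-ol | OCC/C=C(\C)C[C@@H](O[Si](C)(C)C(C)(C)C)C=C=C | intermediate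
11 | but-2-yn-1-ol | CC#CCO | starting material
12 | sodium 2,2-bis(2-methoxyethoxy)-3-methyl-1,2-oxaaluminat-3-ene | CC1=CCO[Al-]1(OCCOC)OCCOC.[Na+] | intermediate
13 | (2Z)-3-iodobut-2-en-1-ol | C/C(I)=C/CO | intermediate
14 | (2Z)-3-iodobut-2-enyl triethylsilyl ether | C/C(I)=C/CO[Si](CC)(CC)CC | intermediate
15 | (3E,6R)-6-(tert-butyldimethylsilyloxy)-4-methylnona-3,7,8-trienal | O=CC/C=C(\C)C[C@@H](O[Si](C)(C)C(C)(C)C)C=C=C | intermediate
16 | (2Z,4S,6E,9R)-9-(tert-butyldimethylsilyloxy)-3,7-dimethyl-1-(triethylsilyloxy)dodeca-2,6,10,11-tetraen-4-ol | CC[Si](CC)(CC)OC/C=C(/C)[C@@H](O)C/C=C(\C)C[C@@H](O[Si](C)(C)C(C)(C)C)C=C=C | intermediate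
17 | 3-methylbutanoate of 16 | CC[Si](CC)(CC)OC/C=C(/C)[C@@H](OC(=O)CC(C)C)C/C=C(\C)C[C@@H](O[Si](C)(C)C(C)(C)C)C=C=C | intermediate
18 | (2Z,4S,6E,9R)-9-(tert-butyldimethylsilyloxy)-1-hydroxy-3,7-dimethyldodeca-2,6,10,11-tetraen-4-yl 3-methylbutanoate | OC/C=C(/C)[C@@H](OC(=O)CC(C)C)C/C=C(\C)C[C@@H](O[Si](C)(C)C(C)(C)C)C=C=C | intermediate
19 | (2Z,4S,6E,9R)-9-(tert-butyldimethylsilyloxy)-3,7-dimethyl-1-oxododeca-2,6,10,11-tetraen-4-yl 3-methylbutanoate | O=C/C=C(/C)[C@@H](OC(=O)CC(C)C)C/C=C(\C)C[C@@H](O[Si](C)(C)C(C)(C)C)C=C=C | intermediate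
20 | oxamolybdacyclopentane (Mo–O6, Mo–C11; CO and solvent ligands on Mo omitted) | C=C1[Mo]O[C@@H]2/C=C(/C)[C@@H](OC(=O)CC(C)C)C/C=C(\C)C[C@@H](O[Si](C)(C)C(C)(C)C)[C@@H]12 | intermediate
21 | (3S,6R,7S,8R)-8-(tert-butyldimethylsilyloxy)-3-(3-methylbutanoyloxy)germacra-1(10)E,4Z,11(13)-trien-12,6-olide | C=C1C(=O)O[C@@H]2/C=C(/C)[C@@H](OC(=O)CC(C)C)C/C=C(\C)C[C@@H](O[Si](C)(C)C(C)(C)C)[C@@H]12 | intermediate
22 | (3S,6R,7R,8R)-8-hydroxy-3-(3-methylbutanoyloxy)germacra-1(10)E,4Z,11(13)-trien-12,6-olide | C=C1C(=O)O[C@@H]2/C=C(/C)[C@@H](OC(=O)CC(C)C)C/C=C(\C)C[C@@H](O)[C@@H]12 | intermediate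
23 | methyl angelate | C/C=C(/C)C(=O)OC | starting material
24 | (2Z)-2-methylbut-2-en-1-ol | C/C=C(/C)CO | intermediate
25 | [(2R,3S)-2,3-dimethyloxiran-2-yl]methanol | OC[C@@]1(C)O[C@H]1C | intermediate
26 | (2S,3S)-2,3-dimethyloxirane-2-carboxylic acid | OC(=O)[C@@]1(C)O[C@H]1C | intermediate
27 | (2S,3S)-2,3-dimethyloxirane-2-carboxylic 2,4,6-trichlorobenzoic anhydride | O=C(OC(=O)[C@@]1(C)O[C@H]1C)c1c(Cl)cc(Cl)cc1Cl | intermediate
28 | (3S,6R,7R,8R)-8-[(2S,3S)-2,3-epoxy-2-methylbutanoyloxy]-3-(3-methylbutanoyloxy)germacra-1(10)E,4Z,11(13)-trien-12,6-olide | C=C1C(=O)O[C@@H]2/C=C(/C)[C@@H](OC(=O)CC(C)C)C/C=C(\C)C[C@@H](OC(=O)[C@@]3(C)O[C@H]3C)[C@@H]12 | intermediate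
29 | CNP0167461.1 | C=C1C(=O)O[C@@H]2/C=C(/C)[C@@H](OC(=O)CC(C)C)C[C@H]3O[C@]3(C)C[C@@H](OC(=O)[C@@]3(C)O[C@H]3C)[C@@H]12 | target

**Step count**
- Total steps: 19.
- Longest linear sequence: 14 (steps 1–5, 8–14, 18, 19).

**Steps most likely to fail**

1. Step 13 (labelled step).
- Risks: oligomerisation may outrun the ten-membered ring closure. The two chain ends may bind to different metal centres. The distal allene π-bond may be engaged. Facial control at C7/C6 may be poor. The Z-enal may isomerise, or the allylic ester may ionise, on Mo(0).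
- Fallback (known reaction types only): it sets out from 19 and comes back at 21. Pd(OAc)2-catalysed 1,2-dibromination of the allene (LiBr, p-benzoquinone, AcOH, rt) proceeds by bromopalladation to a 2-bromo-π-allyl complex and leaves the trisubstituted alkenes alone; it should give the (Z)-2-bromoallylic bromide F1. Nickel-free CrCl2 in THF at high dilution then converts only the allylic C–Br bond into a 2-bromoallylchromium(III) reagent. Its intramolecular Nozaki–Hiyama allylation of the enal (γ-attack at C7, chair transition state, anti adduct, which corresponds to the trans-lactone) closes the ten-membered ring to the 2-bromoalkenyl carbinol F2. Pd(PPh3)4-catalysed carbonylative lactonisation (CO 1 atm, Et3N, MeCN, 60 °C) of the vinyl bromide and the C6 hydroxyl then forms C11–C12 and O–C12 and gives 21.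

2. Step 19.
- Risks: facial selectivity may be poor if a second ring conformer exposes the other face of C1=C10. The deactivated C4=C5 alkene may be over-oxidised.
- Fallback: it sets out from 17 and comes back at 29; the epoxide is set under reagent control on the open chain and carried through the ring closure. Shi epoxidation (D-fructose-derived ketone, Oxone, K2CO3 buffer, MeCN/dimethoxymethane, 0 °C) of 17 should give the acyclic (1R,10R)-epoxide F3, because the isolated E-trisubstituted alkene is the most electron-rich π-bond and the catalyst selects the face. Pyridine-buffered HF·pyridine frees the primary allylic alcohol F4. Dess–Martin oxidation gives the epoxy enal F5. The cyclocarbonylation of step 13 gives the epoxy lactone silyl ether F6. Buffered HF·pyridine gives the C8 alcohol F7. Yamaguchi esterification with 26 through 27 gives 29.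

3. Step 9.
- Risks: ligand control of the carbonyl face may be insufficient with a Z-trisubstituted alkenylchromium reagent. C1=C10 of the aldehyde may migrate into conjugation before coupling.
- Fallback: it sets out from 15 and 14 and comes back at 16; the C3 configuration is set by reduction instead of addition. Ligand-free NiCl2/CrCl2 coupling (DMSO/THF, rt) gives the C3-epimeric carbinol mixture F8. Dess–Martin oxidation gives the Z-enone F9. Corey–Bakshi–Shibata reduction with (R)-Me-CBS and catecholborane (toluene, −78 °C), with the α-methylalkenyl group as the large substituent, should give the (4S)-alcohol 16.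

**Further compounds**
F1 | step 13 | (2Z,4S,6E,9R,10Z)-11,12-dibromo-9-(tert-butyldimethylsilyloxy)-3,7-dimethyl-1-oxododeca-2,6,10-trien-4-yl 3-methylbutanoate | O=C/C=C(/C)[C@@H](OC(=O)CC(C)C)C/C=C(\C)C[C@@H](O[Si](C)(C)C(C)(C)C)/C=C(\Br)CBr
F2 | step 13 | ten-membered (1(10)E,4Z)-dienyl carbinol with 6-OH, 7-(1-bromovinyl), 8-OTBS and 3-O-isovalerate | O[C@@H]1/C=C(/C)[C@@H](OC(=O)CC(C)C)C/C=C(\C)C[C@@H](O[Si](C)(C)C(C)(C)C)[C@H]1C(Br)=C
F3 | step 19 | (1R,10R)-epoxide of 17 | CC[Si](CC)(CC)OC/C=C(/C)[C@@H](OC(=O)CC(C)C)C[C@H]1O[C@]1(C)C[C@@H](O[Si](C)(C)C(C)(C)C)C=C=C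
F4 | step 19 | (1R,10R)-epoxide of 18 | OC/C=C(/C)[C@@H](OC(=O)CC(C)C)C[C@H]1O[C@]1(C)C[C@@H](O[Si](C)(C)C(C)(C)C)C=C=C
F5 | step 19 | (1R,10R)-epoxide of 19 | O=C/C=C(/C)[C@@H](OC(=O)CC(C)C)C[C@H]1O[C@]1(C)C[C@@H](O[Si](C)(C)C(C)(C)C)C=C=C
F6 | step 19 | (1R,10R)-epoxide of 21 | C=C1C(=O)O[C@@H]2/C=C(/C)[C@@H](OC(=O)CC(C)C)C[C@H]3O[C@]3(C)C[C@@H](O[Si](C)(C)C(C)(C)C)[C@@H]12
F7 | step 19 | (1R,10R)-epoxide of 22 | C=C1C(=O)O[C@@H]2/C=C(/C)[C@@H](OC(=O)CC(C)C)C[C@H]3O[C@]3(C)C[C@@H](O)[C@@H]12
F8 | step 9 | C4-epimeric mixture of 16 | CC[Si](CC)(CC)OC/C=C(/C)C(O)C/C=C(\C)C[C@@H](O[Si](C)(C)C(C)(C)C)C=C=C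
F9 | step 9 | (2Z,6E,9R)-9-(tert-butyldimethylsilyloxy)-3,7-dimethyl-1-(triethylsilyloxy)dodeca-2,6,10,11-tetraen-4-one | CC[Si](CC)(CC)OC/C=C(/C)C(=O)C/C=C(\C)C[C@@H](O[Si](C)(C)C(C)(C)C)C=C=C
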